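**Retrosynthetic overview**

1. Target ⇐ acetonide removal and C1 equilibration ⇐ HAT hydrogenation of C4=C4a ⇐ bicyclic β,γ-enone.
2. Key disconnection C5–C6 (closes ring B, makes the C6 quaternary centre): 6-endo 1,6-addition of a tertiary β-titanoxy radical, from Cp2TiCl opening of a Sharpless epoxy alcohol, onto the exocyclic CH2 of a 4-methylidenecyclohex-2-enone. The surviving C–O bond becomes the (S)-carbinol.
3. Dienone ⇐ γ-methylenation of a 5,5,6-trisubstituted cyclohex-2-enone; allylic alcohol ⇐ cross-metathesis of an isopropenyl terminus.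
4. C1 side chain ⇐ α′-alkylation with an iodide from (R)-2-methylglycidol; C8a ⇐ Cu-catalysed asymmetric conjugate addition to 3-methylcyclohex-2-enone, then dehydrogenation.
5. Ring order: ring A is bought as 3-methylcyclohex-2-enone; ring B is closed late by the radical step; the ring-fusion hydrogen is set last.

Convention: in the Why lines, locants C1–C8a are those of the decalone core of the target (C1 carries the pentyl chain, C2 is the ketone, C6 carries the methyl and the diol, C8a the angular methyl). From step 6 on, C1 is carried as an epimer mixture, and from step 7 on the allylic alcohol as an E/Z mixture; the major isomer is drawn and both converge (steps 10 and 12).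

Assumption: (R)-2-methylglycidol, (Z)-but-2-ene-1,4-diol and both enantiomers of the imidazolinium NHC precursor are taken as commercial.

**Step 1**
Reactants: 1 3-methylcyclohex-2-en-1-one; 2 4-bromo-2-methylbut-1-ene
Product: 4 (3R)-3-methyl-3-(3-methylbut-3-en-1-yl)cyclohexan-1-one, via Grignard reagent 3 (not isolated)
Conditions: 2, Mg, Et2O, rt; then 1, Cu(OTf)2 (3 mol %), chiral imidazolinium chloride (NHC precursor, 4 mol %), Et2O, 0 °C; aq. NH4Cl
Reagents that add atoms: none
Why: Copper–NHC-catalysed asymmetric conjugate addition of a Grignard reagent to a β-methyl cyclohexenone (Alexakis type) builds the C8a quaternary centre under catalyst control, the ligand enantiomer being the one that gives the (R)-ketone.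

**Step 2**
Reactants: 4 (3R)-3-methyl-3-(3-methylbut-3-en-1-yl)cyclohexan-1-one
Product: 5 (5S)-5-methyl-5-(3-methylbut-3-en-1-yl)cyclohex-2-en-1-one
Conditions: IBX (2.5 equiv), DMSO/fluorobenzene, 70 °C
Reagents that add atoms: none
Why: IBX dehydrogenation of a ketone (Nicolaou) can only go to C3=C4 because the other α-carbon has no β-hydrogen; the stereocentre is untouched (R to S is a CIP priority change only).

**Step 3**
Reactants: 6 [(2R)-2-methyloxiran-2-yl]methanol; 7 ethenylmagnesium bromide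
Product: 8 (2S)-2-methylpent-4-ene-1,2-diol
Conditions: 7 (2.5 equiv), CuI (10 mol %), THF, −30 to 0 °C; aq. NH4Cl
Reagents that add atoms: none
Why: Copper-catalysed Grignard opening of the epoxide at its CH2 terminus (SN2), after deprotonation of the alcohol by the first equivalent, leaves the tertiary C–O bond and so the stereocentre intact (R to S by CIP only).

**Step 4**
Reactants: 8 (2S)-2-methylpent-4-ene-1,2-diol
Product: 9 (4S)-2,2,4-trimethyl-4-(prop-2-en-1-yl)-1,3-dioxolane
Conditions: Me2C(OMe)2, TsOH (cat.), CH2Cl2, rt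
Reagents that add atoms: 2,2-dimethoxypropane, COC(C)(C)OC
Why: Acid-catalysed transketalisation protects the 1,2-diol as an acetonide for the enolate and titanium steps; no stereocentre is touched.

**Step 5**
Reactants: 9 (4S)-2,2,4-trimethyl-4-(prop-2-en-1-yl)-1,3-dioxolane
Product: 11 (4S)-4-(3-iodopropyl)-2,2,4-trimethyl-1,3-dioxolane, via B-alkyl-9-BBN 10 (not isolated)
Conditions: 9-BBN-H, THF, 0 °C to rt; then NaOMe, I2, MeOH, 0 °C
Reagents that add atoms: iodine, [I][I]
Why: Anti-Markovnikov hydroboration followed by Brown iodinolysis of the primary B–C bond gives the primary iodide; the remote stereocentre is untouched.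

**Step 6**
Reactants: 5 (5S)-5-methyl-5-(3-methylbut-3-en-1-yl)cyclohex-2-en-1-one; 11 (4S)-4-(3-iodopropyl)-2,2,4-trimethyl-1,3-dioxolane
Product: 13 (5S,6R)-5-methyl-5-(3-methylbut-3-en-1-yl)-6-{3-[(4S)-2,2,4-trimethyl-1,3-dioxolan-4-yl]propyl}cyclohex-2-en-1-one, via lithium enolate 12 (not isolated)
Conditions: LiN(i-Pr)2 (LDA), THF, −78 °C; then 11, HMPA, −78 to 0 °C
Reagents that add atoms: none
Why: Kinetic deprotonation of the enone gives only the cross-conjugated α′-enolate (C1 is the only sp3 α-carbon), and SN2 alkylation occurs mainly anti to the longer C8a substituent; this α-keto centre is epimerisable and is fixed in step 12.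

**Step 7**
Reactants: 13 (5S,6R)-5-methyl-5-(3-methylbut-3-en-1-yl)-6-{3-[(4S)-2,2,4-trimethyl-1,3-dioxolan-4-yl]propyl}cyclohex-2-en-1-one; 14 (2Z)-but-2-ene-1,4-diol
Product: 15 (5S,6R)-5-[(3E)-5-hydroxy-3-methylpent-3-en-1-yl]-5-methyl-6-{3-[(4S)-2,2,4-trimethyl-1,3-dioxolan-4-yl]propyl}cyclohex-2-en-1-one
Conditions: 14 (4 equiv), second-generation Hoveyda–Grubbs catalyst [RuCl2(H2IMes)(=CH–C6H4–2-OiPr)] (8 mol %), CH2Cl2, 40 °C
Reagents that add atoms: none
Why: Olefin cross-metathesis of the 1,1-disubstituted alkene with an allylic alcohol partner gives the trisubstituted allylic alcohol (E major, roughly 3:1); the geometry does not matter because this carbon becomes a planar radical in step 10, and the ring enone is not a metathesis partner.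

**Step 8**
Reactants: 15 (5S,6R)-5-[(3E)-5-hydroxy-3-methylpent-3-en-1-yl]-5-methyl-6-{3-[(4S)-2,2,4-trimethyl-1,3-dioxolan-4-yl]propyl}cyclohex-2-en-1-one
Product: 19 (5R,6R)-5-[(3E)-5-hydroxy-3-methylpent-3-en-1-yl]-5-methyl-4-methylidene-6-{3-[(4S)-2,2,4-trimethyl-1,3-dioxolan-4-yl]propyl}cyclohex-2-en-1-one, via bis-silyl dienol ether 16 (not isolated), via Mannich base 17 (not isolated), via ammonium iodide 18 (not isolated)
Conditions: TMSOTf (2.5 equiv), Et3N, CH2Cl2, 0 °C; then Me2N=CH2 I (Eschenmoser's salt), rt; then MeI; then DBU; aq. citric acid, then NaHCO3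
Reagents that add atoms: N,N-dimethylmethyleneiminium iodide (Eschenmoser's salt), C=[N+](C)C.[I-]
Why: One-pot γ-methylenation as used for 6-methylene-4-en-3-one steroids: thermodynamic linear silyl dienol ether, vinylogous Mannich reaction at the γ-carbon (C4a), quaternisation and E1cB elimination install C5 as an exocyclic CH2; no stereocentre is made (S to R at C8a is a CIP change only).

**Step 9**
Reactants: 19 (5R,6R)-5-[(3E)-5-hydroxy-3-methylpent-3-en-1-yl]-5-methyl-4-methylidene-6-{3-[(4S)-2,2,4-trimethyl-1,3-dioxolan-4-yl]propyl}cyclohex-2-en-1-one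
Product: 20 (5R,6R)-5-{2-[(2R,3R)-3-(hydroxymethyl)-2-methyloxiran-2-yl]ethyl}-5-methyl-4-methylidene-6-{3-[(4S)-2,2,4-trimethyl-1,3-dioxolan-4-yl]propyl}cyclohex-2-en-1-one
Conditions: Ti(OiPr)4 (10 mol %), D-(−)-diethyl tartrate (12 mol %), t-BuOOH, 4 Å MS, CH2Cl2, −20 °C
Reagents that add atoms: tert-butyl hydroperoxide, CC(C)(C)OO
Why: Sharpless–Katsuki asymmetric epoxidation is reagent-controlled and makes the carbinol carbon (R) in the epoxide from both the E and the Z allylic alcohol (it becomes the (S)-carbinol of the target by CIP once the other C–O bond is cut); the electron-poor dienone is inert.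

**Step 10**
Reactants: 20 (5R,6R)-5-{2-[(2R,3R)-3-(hydroxymethyl)-2-methyloxiran-2-yl]ethyl}-5-methyl-4-methylidene-6-{3-[(4S)-2,2,4-trimethyl-1,3-dioxolan-4-yl]propyl}cyclohex-2-en-1-one
Product: 23 (1R,6S,8aR)-6-[(1S)-1,2-dihydroxyethyl]-6,8a-dimethyl-1-{3-[(4S)-2,2,4-trimethyl-1,3-dioxolan-4-yl]propyl}-3,5,6,7,8,8a-hexahydronaphthalen-2(1H)-one, via β-titanoxy radical 21 (not isolated), via titanium dienolate 22 (not isolated)
Conditions: Cp2TiCl2 (20 mol %), Mn dust, 2,4,6-collidine·HCl, THF, rt; aq. NaH2PO4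
Reagents that add atoms: none
Why: Proposed new method: Cp2TiCl (trivalent titanium, formed in situ) opens the epoxide homolytically at the tertiary carbon to radical 21, which adds 6-endo to the electrophilic exocyclic CH2 of the dienone (Giese-type 1,6-addition) through a chair transition state with the bulky titanoxy-bearing group equatorial and the methyl axial, anti to the angular methyl. This forms the C5–C6 bond, ring B and the (6S) quaternary centre, while the untouched carbinol C–O bond keeps its step 9 configuration; a second Cp2TiCl reduces the oxypentadienyl radical to dienolate 22, which collidinium protonates at C3 to the β,γ-enone. Closest known reaction type: Nugent–RajanBabu/Gansäuer titanocene-mediated epoxide-opening radical cyclisations onto α,β-unsaturated carbonyl acceptors.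

**Step 11**
Reactants: 23 (1R,6S,8aR)-6-[(1S)-1,2-dihydroxyethyl]-6,8a-dimethyl-1-{3-[(4S)-2,2,4-trimethyl-1,3-dioxolan-4-yl]propyl}-3,5,6,7,8,8a-hexahydronaphthalen-2(1H)-one
Product: 24 (1R,4aS,6S,8aS)-6-[(1S)-1,2-dihydroxyethyl]-6,8a-dimethyl-1-{3-[(4S)-2,2,4-trimethyl-1,3-dioxolan-4-yl]propyl}octahydronaphthalen-2(1H)-one
Conditions: Mn(dpm)3 (10 mol %), PhSiH3, t-BuOOH, i-PrOH, rt
Reagents that add atoms: none
Why: Mn-catalysed hydrogen-atom-transfer hydrogenation (Shenvi) puts H on C4 and then on the tertiary C4a radical from the face anti to the adjacent angular methyl, giving the thermodynamically preferred trans ring fusion (4aS); ketone, diol and acetonide are inert.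

**Step 12**
Reactants: 24 (1R,4aS,6S,8aS)-6-[(1S)-1,2-dihydroxyethyl]-6,8a-dimethyl-1-{3-[(4S)-2,2,4-trimethyl-1,3-dioxolan-4-yl]propyl}octahydronaphthalen-2(1H)-one
Product: 25 (1R,4aS,6S,8aS)-6-[(1S)-1,2-dihydroxyethyl]-1-[(4S)-4,5-dihydroxy-4-methylpentyl]-6,8a-dimethyloctahydronaphthalen-2(1H)-one
Conditions: 2 M HCl, THF, rt; then K2CO3, MeOH, rt
Reagents that add atoms: none
Why: Acetal hydrolysis frees the side-chain diol, and enolisation equilibrates the α-keto centre C1 to the more stable equatorial (1R) epimer, so both C1 epimers carried from step 6 converge on the target.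

**Compound list**

1 | 3-methylcyclohex-2-en-1-one | CC1=CC(=O)CCC1 | starting material
2 | 4-bromo-2-methylbut-1-ene | C=C(C)CCBr | starting material
3 | (3-methylbut-3-en-1-yl)magnesium bromide | C=C(C)CC[Mg]Br | intermediate (not isolated)
4 | (3R)-3-methyl-3-(3-methylbut-3-en-1-yl)cyclohexan-1-one | O=C1CCC[C@](C)(CCC(C)=C)C1 | intermediate
5 | (5S)-5-methyl-5-(3-methylbut-3-en-1-yl)cyclohex-2-en-1-one | O=C1C=CC[C@](C)(CCC(C)=C)C1 | intermediate
6 | [(2R)-2-methyloxiran-2-yl]methanol | C[C@@]1(CO)CO1 | starting material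
7 | ethenylmagnesium bromide | C=C[Mg]Br | starting material
8 | (2S)-2-methylpent-4-ene-1,2-diol | C[C@@](O)(CO)CC=C | intermediate
9 | (4S)-2,2,4-trimethyl-4-(prop-2-en-1-yl)-1,3-dioxolane | C[C@]1(CC=C)COC(C)(C)O1 | intermediate
10 | 9-{3-[(4S)-2,2,4-trimethyl-1,3-dioxolan-4-yl]propyl}-9-borabicyclo[3.3.1]nonane | C[C@]1(CCCB2C3CCCC2CCC3)COC(C)(C)O1 | intermediate (not isolated)
11 | (4S)-4-(3-iodopropyl)-2,2,4-trimethyl-1,3-dioxolane | C[C@]1(CCCI)COC(C)(C)O1 | intermediate
12 | lithium α′-enolate (cross-conjugated dienolate) of 5 | [Li]OC1=C[C@@](C)(CCC(C)=C)CC=C1 | intermediate (not isolated)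
13 | (5S,6R)-5-methyl-5-(3-methylbut-3-en-1-yl)-6-{3-[(4S)-2,2,4-trimethyl-1,3-dioxolan-4-yl]propyl}cyclohex-2-en-1-one (major C6 epimer drawn) | O=C1C=CC[C@](C)(CCC(C)=C)[C@H]1CCC[C@@]2(C)COC(C)(C)O2 | intermediate
14 | (2Z)-but-2-ene-1,4-diol | OC/C=C\CO | starting material
15 | (5S,6R)-5-[(3E)-5-hydroxy-3-methylpent-3-en-1-yl]-5-methyl-6-{3-[(4S)-2,2,4-trimethyl-1,3-dioxolan-4-yl]propyl}cyclohex-2-en-1-one (E isomer drawn) | O=C1C=CC[C@](C)(CC/C(C)=C/CO)[C@H]1CCC[C@@]2(C)COC(C)(C)O2 | intermediate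
16 | bis(trimethylsilyl) derivative of 15: linear 2-silyloxy-1,3-diene with the side-chain alcohol O-silylated | C[Si](C)(C)OC1=CC=C[C@](C)(CC/C(C)=C/CO[Si](C)(C)C)[C@H]1CCC[C@@]2(C)COC(C)(C)O2 | intermediate (not isolated)
17 | γ-(dimethylaminomethyl) enone (Mannich base, both epimers at the new centre) | O=C1C=CC(CN(C)C)[C@](C)(CC/C(C)=C/CO[Si](C)(C)C)[C@H]1CCC[C@@]2(C)COC(C)(C)O2 | intermediate (not isolated)
18 | N-methyl quaternary ammonium iodide of 17 | O=C1C=CC(C[N+](C)(C)C)[C@](C)(CC/C(C)=C/CO[Si](C)(C)C)[C@H]1CCC[C@@]2(C)COC(C)(C)O2.[I-] | intermediate (not isolated)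
19 | (5R,6R)-5-[(3E)-5-hydroxy-3-methylpent-3-en-1-yl]-5-methyl-4-methylidene-6-{3-[(4S)-2,2,4-trimethyl-1,3-dioxolan-4-yl]propyl}cyclohex-2-en-1-one | O=C1C=CC(=C)[C@](C)(CC/C(C)=C/CO)[C@H]1CCC[C@@]2(C)COC(C)(C)O2 | intermediate
20 | (5R,6R)-5-{2-[(2R,3R)-3-(hydroxymethyl)-2-methyloxiran-2-yl]ethyl}-5-methyl-4-methylidene-6-{3-[(4S)-2,2,4-trimethyl-1,3-dioxolan-4-yl]propyl}cyclohex-2-en-1-one | O=C1C=CC(=C)[C@](C)(CC[C@@]2(C)O[C@@H]2CO)[C@H]1CCC[C@@]3(C)COC(C)(C)O3 | intermediate
21 | tertiary C6 radical with Cp2(Cl)Ti–O on the carbinol carbon | O=C1C=CC(=C)[C@](C)(CC[C](C)[C@H](O[Ti](Cl)(C2C=CC=C2)C2C=CC=C2)CO)[C@H]1CCC[C@@]3(C)COC(C)(C)O3 | intermediate (not isolated)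
22 | cyclised titanium dienolate (C2–O–Ti, C2=C3, C4=C4a; carbinol O–Ti) | C[C@]3(CCC[C@H]1C(O[Ti](Cl)(C4C=CC=C4)C4C=CC=C4)=CC=C2C[C@@](C)([C@H](O[Ti](Cl)(C4C=CC=C4)C4C=CC=C4)CO)CC[C@@]21C)COC(C)(C)O3 | intermediate (not isolated)
23 | (1R,6S,8aR)-6-[(1S)-1,2-dihydroxyethyl]-6,8a-dimethyl-1-{3-[(4S)-2,2,4-trimethyl-1,3-dioxolan-4-yl]propyl}-3,5,6,7,8,8a-hexahydronaphthalen-2(1H)-one | C[C@]3(CCC[C@H]1C(=O)CC=C2C[C@@](C)([C@H](O)CO)CC[C@@]21C)COC(C)(C)O3 | intermediate
24 | (1R,4aS,6S,8aS)-6-[(1S)-1,2-dihydroxyethyl]-6,8a-dimethyl-1-{3-[(4S)-2,2,4-trimethyl-1,3-dioxolan-4-yl]propyl}octahydronaphthalen-2(1H)-one | C[C@]3(CCC[C@H]1C(=O)CC[C@H]2C[C@@](C)([C@H](O)CO)CC[C@@]21C)COC(C)(C)O3 | intermediate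
25 | (1R,4aS,6S,8aS)-6-[(1S)-1,2-dihydroxyethyl]-1-[(4S)-4,5-dihydroxy-4-methylpentyl]-6,8a-dimethyloctahydronaphthalen-2(1H)-one | C[C@@](O)(CO)CCC[C@H]1C(=O)CC[C@H]2C[C@@](C)([C@H](O)CO)CC[C@@]21C | target

**Step count and risks**

Total: 12 steps. Longest linear sequence: 10 steps (6 → 8 → 9 → 11 → 13 → 15 → 19 → 20 → 23 → 24 → 25).

Step 10 is the most likely to fail. Cp2TiCl may reduce the dienone or deoxygenate the epoxide before cyclisation, and the C6 facial selectivity rests on one chair preference. The fallback sets out from 20 and comes back at 23. Open the epoxide of 20 at its tertiary carbon with MgBr2·OEt2 to the bromohydrin (5R,6R)-5-[(3S,4R)-3-bromo-4,5-dihydroxy-3-methylpentyl]-5-methyl-4-methylidene-6-{3-[(4S)-2,2,4-trimethyl-1,3-dioxolan-4-yl]propyl}cyclohex-2-en-1-one F1. Then generate the same tertiary radical without titanium by photoredox reduction of the C–Br bond (Ir(ppy)3, Hantzsch ester, i-Pr2NEt, MeCN, blue light); 6-endo Giese closure, reduction of the dienyl radical and protonation give 23.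

Step 11 is the second risk. The hydrogen must enter C4a on the face that carries the axial C6 methyl (1,3-diaxial), so the usual anti-to-angular-methyl preference may be eroded and cis-fused material may form. The fallback sets out from 23 and comes back at 24. Isomerise 23 with DBU (toluene, 60 °C) to the conjugated enone (1R,4aR,6S,8aS)-6-[(1S)-1,2-dihydroxyethyl]-6,8a-dimethyl-1-{3-[(4S)-2,2,4-trimethyl-1,3-dioxolan-4-yl]propyl}-4a,5,6,7,8,8a-hexahydronaphthalen-2(1H)-one F2, in which C4a is a γ-position and equilibrates towards the trans fusion. Then hydrogenate C3=C4 (H2, Pd/C, EtOAc), which creates no stereocentre, to reach 24; the minor cis isomer is recycled through the equilibration.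

Step 8 is the third risk. The Mannich step may attack the α-carbon C3 instead of the hindered γ-carbon C4a, and the free alcohol complicates the silylation. The fallback sets out from 13 and comes back at 19, moving the methylenation before the metathesis and using enamine chemistry. Condense 13 with pyrrolidine (benzene, reflux) to the linear dienamine 1-[(5S,6R)-5-methyl-5-(3-methylbut-3-en-1-yl)-6-{3-[(4S)-2,2,4-trimethyl-1,3-dioxolan-4-yl]propyl}cyclohexa-1,3-dien-1-yl]pyrrolidine F3. Add aqueous formaldehyde at the γ-carbon and hydrolyse to (5S,6R)-4-(hydroxymethyl)-5-methyl-5-(3-methylbut-3-en-1-yl)-6-{3-[(4S)-2,2,4-trimethyl-1,3-dioxolan-4-yl]propyl}cyclohex-2-en-1-one F4. Convert it with MsCl/Et3N to the methanesulfonate of F4 F5 and eliminate with DBU to (5R,6R)-5-methyl-5-(3-methylbut-3-en-1-yl)-4-methylidene-6-{3-[(4S)-2,2,4-trimethyl-1,3-dioxolan-4-yl]propyl}cyclohex-2-en-1-one F6. Cross-metathesis of F6 with 14 under the step 7 conditions gives 19.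

**Further compounds**

F1 | step 10 | (5R,6R)-5-[(3S,4R)-3-bromo-4,5-dihydroxy-3-methylpentyl]-5-methyl-4-methylidene-6-{3-[(4S)-2,2,4-trimethyl-1,3-dioxolan-4-yl]propyl}cyclohex-2-en-1-one | O=C1C=CC(=C)[C@](C)(CC[C@](C)(Br)[C@H](O)CO)[C@H]1CCC[C@@]2(C)COC(C)(C)O2
F2 | step 11 | (1R,4aR,6S,8aS)-6-[(1S)-1,2-dihydroxyethyl]-6,8a-dimethyl-1-{3-[(4S)-2,2,4-trimethyl-1,3-dioxolan-4-yl]propyl}-4a,5,6,7,8,8a-hexahydronaphthalen-2(1H)-one | C[C@]3(CCC[C@H]1C(=O)C=C[C@H]2C[C@@](C)([C@H](O)CO)CC[C@@]21C)COC(C)(C)O3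
F3 | step 8 | 1-[(5S,6R)-5-methyl-5-(3-methylbut-3-en-1-yl)-6-{3-[(4S)-2,2,4-trimethyl-1,3-dioxolan-4-yl]propyl}cyclohexa-1,3-dien-1-yl]pyrrolidine | C1CCN(C1)C1=CC=C[C@](C)(CCC(C)=C)[C@H]1CCC[C@@]2(C)COC(C)(C)O2
F4 | step 8 | (5S,6R)-4-(hydroxymethyl)-5-methyl-5-(3-methylbut-3-en-1-yl)-6-{3-[(4S)-2,2,4-trimethyl-1,3-dioxolan-4-yl]propyl}cyclohex-2-en-1-one (both C4 epimers) | O=C1C=CC(CO)[C@](C)(CCC(C)=C)[C@H]1CCC[C@@]2(C)COC(C)(C)O2
F5 | step 8 | methanesulfonate ester of the primary alcohol of F4 | O=C1C=CC(COS(C)(=O)=O)[C@](C)(CCC(C)=C)[C@H]1CCC[C@@]2(C)COC(C)(C)O2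
F6 | step 8 | (5R,6R)-5-methyl-5-(3-methylbut-3-en-1-yl)-4-methylidene-6-{3-[(4S)-2,2,4-trimethyl-1,3-dioxolan-4-yl]propyl}cyclohex-2-en-1-one | O=C1C=CC(=C)[C@](C)(CCC(C)=C)[C@H]1CCC[C@@]2(C)COC(C)(C)O2
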